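The dihydrofuran ring (O1, C2, C3, C3a, C7a) is made last, by contracting a six-membered ring. The feature exploited is that C3 bears both arene carbon C3a and a one-carbon branch (CH2OH), the retron of a 1,2-aryl shift. The CH2OH carbon is therefore the former C4 carbonyl carbon of an (R)-flavanone. In one operation, PhI(OAc)2 in acidic trimethyl orthoformate moves C4a from C4 to C3, expels C4 as an exocyclic methyl ester, closes the five-membered ring and sets C3 trans to C2. The precursor, a 6-bromo-8-pivaloyloxyflavanone, gets its single stereocentre from a catalytic asymmetric conjugate arylation of a chromone. Ester reduction and a Heck reaction finish the route.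

Key step: step 5

Assumption: (S)-t-BuPyOx is taken to deliver the aryl group to the same enone face as in its additions to cyclic enones, which corresponds to (R)-7. If the sense proves opposite, (R)-t-BuPyOx is used.

Step 1
Reactants: 1 2',3'-dihydroxyacetophenone
Product: 2 3-acetyl-2-hydroxyphenyl pivalate
Conditions: PivCl (1.05 equiv), Et3N (1.1 equiv), CH2Cl2, 0 °C to rt
Reagents that add atoms: pivaloyl chloride, CC(C)(C)C(=O)Cl
Why: Chemoselective O-acylation, in which the 2'-OH is locked in a hydrogen bond to the ketone so the free 3'-OH reacts, and any acyl migration between the catechol oxygens converges on this same chelate-retaining isomer.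

Step 2
Reactants: 2 3-acetyl-2-hydroxyphenyl pivalate
Product: 3 3-acetyl-5-bromo-2-hydroxyphenyl pivalate
Conditions: NBS (1.05 equiv), MeCN, 0 °C to rt
Reagents that add atoms: N-bromosuccinimide, O=C1CCC(=O)N1Br
Why: Electrophilic aromatic bromination directed by the only free phenol, whose two ortho positions are blocked, so bromine should enter para to it, a position that is also meta to the acetyl group.

Step 3
Reactants: 3 3-acetyl-5-bromo-2-hydroxyphenyl pivalate
Product: 5 6-bromo-4-oxo-4H-chromen-8-yl pivalate, via enaminone 4 (not isolated)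
Conditions: Me2NCH(OMe)2 (2.5 equiv), toluene, 90 °C; concentrate; conc. HCl, CH2Cl2, rt to 40 °C
Reagents that add atoms: N,N-dimethylformamide dimethyl acetal, COC(OC)N(C)C
Why: Enaminone formation from the methyl ketone, followed by acid-induced addition–elimination of the phenol with loss of dimethylamine, is the standard chromone synthesis, and the hindered pivalate should resist the methanol set free.

Step 4
Reactants: 5 6-bromo-4-oxo-4H-chromen-8-yl pivalate; 6 3,4-dimethoxyphenylboronic acid
Product: 7 (R)-6-bromo-2-(3,4-dimethoxyphenyl)-4-oxochroman-8-yl pivalate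
Conditions: Pd(OCOCF3)2 (5 mol %), (S)-t-BuPyOx (6 mol %), NH4PF6 (30 mol %), H2O (5 equiv), 6 (2 equiv), ClCH2CH2Cl, 60 °C; recrystallisation
Reagents that add atoms: none
Why: Pd(II)/pyridine-oxazoline-catalysed asymmetric conjugate addition of an arylboronic acid to a chromone, in which the tert-butyl oxazoline blocks one enone face in the migratory insertion and sets C2 as R, the base-free medium avoids retro-oxa-Michael racemisation, and Pd(II) leaves the C–Br bond alone.

Step 5
Reactants: 7 (R)-6-bromo-2-(3,4-dimethoxyphenyl)-4-oxochroman-8-yl pivalate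
Product: 10 methyl (2R,3R)-5-bromo-2-(3,4-dimethoxyphenyl)-7-(pivaloyloxy)-2,3-dihydrobenzofuran-3-carboxylate, via enol ether 8 (not isolated), via iodane ketal 9 (not isolated)
Conditions: PhI(OAc)2 (1.2 equiv), conc. H2SO4 (cat.), HC(OMe)3, 0 °C to rt; aq. NaHCO3
Reagents that add atoms: trimethyl orthoformate, COC(OC)OC; water (work-up), O
Why: Acid and HC(OMe)3 turn ketone 7 into enol ether 8, PhI(OAc)2 attacks its C3 on the face anti to the C2 aryl group, and methanol adds at C4 to give the 2,3-trans iodane ketal 9. In the diequatorial half-chair of 9 the C3–I bond is antiperiplanar to C4–C4a, so C4a shifts from C4 to C3 through a bridged phenonium-type transition state while PhI leaves, pushed by the two ketal oxygens, and the dimethoxycarbenium ion so formed is hydrolysed to the methyl ester on work-up. This is the known hypervalent-iodine (or thallium(III)) oxidative 1,2-aryl-shift ring contraction of flavanones to trans-2-aryl-2,3-dihydrobenzofuran-3-carboxylates. The five-membered ring closes by contraction of the six-membered pyranone (C3–C4a made as C4–C4a breaks; C4a becomes C3a), and C4 ends outside the ring as the carboxyl carbon. C2 is carried over unchanged from 7, and C3 is set by inversion at the trans C3–I centre, which places CO2Me trans to the aryl group, the arrangement that is also favoured thermodynamically. The step needs migration of the A-ring carbon and not of the electron-rich C2 aryl group: only C4a is aligned in the diequatorial conformer, the aryl shift would need the diaxial conformer that suffers a 1,3-diaxial contact between aryl group and ketal methoxy group, and the ring oxygen on C8a (ortho to C4a) raises the migratory aptitude of C4a.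

Step 6
Reactants: 10 methyl (2R,3R)-5-bromo-2-(3,4-dimethoxyphenyl)-7-(pivaloyloxy)-2,3-dihydrobenzofuran-3-carboxylate
Product: 11 (2R,3S)-5-bromo-2-(3,4-dimethoxyphenyl)-3-(hydroxymethyl)-2,3-dihydrobenzofuran-7-ol
Conditions: DIBAL-H (6 equiv), CH2Cl2, −78 to 0 °C; aq. Rochelle salt
Reagents that add atoms: none
Why: Hydride reduction with DIBAL-H converts the methyl ester into the primary alcohol and cleaves the aryl pivalate in the same operation, without basic conditions that could epimerise C3 or open the ring by E1cB, so both stereocentres (the C3 descriptor changes only by CIP ranking) and the C–Br bond are untouched.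

Step 7
Reactants: 11 (2R,3S)-5-bromo-2-(3,4-dimethoxyphenyl)-3-(hydroxymethyl)-2,3-dihydrobenzofuran-7-ol; 12 acrylic acid
Product: 13 (E)-3-[(2R,3S)-2-(3,4-dimethoxyphenyl)-7-hydroxy-3-(hydroxymethyl)-2,3-dihydrobenzofuran-5-yl]acrylic acid (target)
Conditions: Pd(OAc)2 (5 mol %), P(o-tol)3 (12 mol %), Et3N (4 equiv), 12 (2 equiv), degassed DMF, 100 °C; then aq. citric acid
Reagents that add atoms: none
Why: The Mizoroki–Heck reaction of the aryl bromide with acrylic acid proceeds by syn insertion and syn β-hydride elimination to give the E-cinnamic acid, tolerates the free phenol and alcohol, and does not touch C2 or C3.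

Compound list
1 | 1-(2,3-dihydroxyphenyl)ethan-1-one (2',3'-dihydroxyacetophenone) | CC(=O)c1cccc(O)c1O | starting material
2 | 3-acetyl-2-hydroxyphenyl pivalate | CC(=O)c1cccc(OC(=O)C(C)(C)C)c1O | intermediate
3 | 3-acetyl-5-bromo-2-hydroxyphenyl pivalate | CC(=O)c1cc(Br)cc(OC(=O)C(C)(C)C)c1O | intermediate
4 | 5-bromo-3-[(E)-3-(dimethylamino)acryloyl]-2-hydroxyphenyl pivalate (enaminone) | CN(C)/C=C/C(=O)c1cc(Br)cc(OC(=O)C(C)(C)C)c1O | intermediate
5 | 6-bromo-4-oxo-4H-chromen-8-yl pivalate | O=c1ccoc2c(OC(=O)C(C)(C)C)cc(Br)cc12 | intermediate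
6 | 3,4-dimethoxyphenylboronic acid | COc1ccc(B(O)O)cc1OC | starting material
7 | (R)-6-bromo-2-(3,4-dimethoxyphenyl)-4-oxochroman-8-yl pivalate | COc1ccc([C@@H]2Oc3c(OC(=O)C(C)(C)C)cc(Br)cc3C(=O)C2)cc1OC | intermediate
8 | (R)-6-bromo-2-(3,4-dimethoxyphenyl)-4-methoxy-2H-chromen-8-yl pivalate (enol ether) | COc1ccc([C@@H]2Oc3c(OC(=O)C(C)(C)C)cc(Br)cc3C(OC)=C2)cc1OC | intermediate
9 | 2,3-trans-3-[acetoxy(phenyl)-λ3-iodanyl]-6-bromo-2-(3,4-dimethoxyphenyl)-4,4-dimethoxychroman-8-yl pivalate, C2 as in 7 (iodane ketal) | COc1ccc([C@@H]2Oc3c(OC(=O)C(C)(C)C)cc(Br)cc3C(OC)(OC)[C@H]2I(OC(C)=O)c4ccccc4)cc1OC | intermediate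
10 | methyl (2R,3R)-5-bromo-2-(3,4-dimethoxyphenyl)-7-(pivaloyloxy)-2,3-dihydrobenzofuran-3-carboxylate (2,3-trans) | COc1ccc([C@@H]2Oc3c(OC(=O)C(C)(C)C)cc(Br)cc3[C@H]2C(=O)OC)cc1OC | intermediate
11 | (2R,3S)-5-bromo-2-(3,4-dimethoxyphenyl)-3-(hydroxymethyl)-2,3-dihydrobenzofuran-7-ol (2,3-trans) | COc1ccc([C@@H]2Oc3c(O)cc(Br)cc3[C@H]2CO)cc1OC | intermediate
12 | acrylic acid | C=CC(=O)O | starting material
13 | (E)-3-[(2R,3S)-2-(3,4-dimethoxyphenyl)-7-hydroxy-3-(hydroxymethyl)-2,3-dihydrobenzofuran-5-yl]acrylic acid | COc1ccc([C@@H]2Oc3c(O)cc(/C=C/C(=O)O)cc3[C@H]2CO)cc1OC | target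

Total step count: 7. Longest linear sequence: 7 steps (1 to 13).

Steps most likely to fail

Step 5. Four processes could compete with the wanted shift:
- a 1,2-shift of the electron-rich C2 aryl group;
- dehydrogenation across C2–C3;
- solvolysis of the C3–I bond by methanol;
- erosion of the enantiomeric purity by acid-induced reversible opening of the C2–O1 bond before iodination.

The fallback replaces cation chemistry by carbene chemistry, in which the aryl-shift channel from C2 does not exist. It sets out from 7. Condensation with tert-butoxybis(dimethylamino)methane should give the 3-(dimethylaminomethylene)flavanone F1. Diazo transfer from tosyl azide to this enaminone should give the 3-diazoflavanone F2. Irradiation at 365 nm in methanol should trigger a Wolff rearrangement in which C4a again moves from C4 to C3, giving the ring-contracted ketene F3, which adds methanol. The kinetically protonated cis ester F4 formed beside the trans ester is equilibrated at C3 with catalytic DBU in toluene. The sequence comes back to the route at 10.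

Step 4. Transmetalation and insertion may be slow, the electron-rich boronic acid may protodeboronate, or facial selectivity may be insufficient. The fallback separates bond formation from enantiocontrol and sets out from 5 and 6. The same conjugate addition with the achiral ligand 2,2'-bipyridine should give the racemic flavanone F5. A kinetic resolution follows, by asymmetric transfer hydrogenation (RuCl(p-cymene)[(S,S)-TsDPEN], HCO2Na, H2O/EtOAc, rt). It should reduce the (S)-enantiomer, which is matched for the 2,4-cis product, to the cis-(2S,4S)-flavan-4-ol F6. The (R)-ketone is left unreacted, is separated by chromatography, and is the point where the fallback comes back to the route, at 7.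

Step 3. The pivaloyl group may be lost or may migrate from oxygen to oxygen under methanol and dimethylamine at 90 °C, and the phenol may be O-methylated by the amide acetal. The fallback installs the protecting group only after the chromone exists and sets out from 1. Bromination (Br2, AcOH) para to the 2'-OH should give 5'-bromo-2',3'-dihydroxyacetophenone F7. The amide acetal then gives the enaminone F8, which closes with HCl to 6-bromo-8-hydroxychromone F9. Its only remaining hydroxyl group is acylated with PivCl/Et3N, and the fallback comes back to the route at 5.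

Further compounds
F1 | step 5 | (E)-3-(dimethylaminomethylene) derivative of 7, C2 as in 7 | COc1ccc([C@@H]2Oc3c(OC(=O)C(C)(C)C)cc(Br)cc3C(=O)/C2=C/N(C)C)cc1OC
F2 | step 5 | 3-diazo derivative of 7, C2 as in 7 | COc1ccc([C@@H]2Oc3c(OC(=O)C(C)(C)C)cc(Br)cc3C(=O)C2=[N+]=[N-])cc1OC
F3 | step 5 | 5-bromo-2-(3,4-dimethoxyphenyl)-3-(oxomethylidene)-2,3-dihydrobenzofuran-7-yl pivalate (ketene), C2 as in 7 | COc1ccc([C@@H]2Oc3c(OC(=O)C(C)(C)C)cc(Br)cc3C2=C=O)cc1OC
F4 | step 5 | methyl (2R,3S)-5-bromo-2-(3,4-dimethoxyphenyl)-7-(pivaloyloxy)-2,3-dihydrobenzofuran-3-carboxylate (2,3-cis epimer of 10) | COc1ccc([C@@H]2Oc3c(OC(=O)C(C)(C)C)cc(Br)cc3[C@@H]2C(=O)OC)cc1OC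
F5 | step 4 | racemic 6-bromo-2-(3,4-dimethoxyphenyl)-4-oxochroman-8-yl pivalate | COc1ccc(C2Oc3c(OC(=O)C(C)(C)C)cc(Br)cc3C(=O)C2)cc1OC
F6 | step 4 | (2S,4S)-6-bromo-2-(3,4-dimethoxyphenyl)-4-hydroxychroman-8-yl pivalate (2,4-cis) | COc1ccc([C@H]2Oc3c(OC(=O)C(C)(C)C)cc(Br)cc3[C@@H](O)C2)cc1OC
F7 | step 3 | 1-(5-bromo-2,3-dihydroxyphenyl)ethan-1-one | CC(=O)c1cc(Br)cc(O)c1O
F8 | step 3 | (E)-1-(5-bromo-2,3-dihydroxyphenyl)-3-(dimethylamino)prop-2-en-1-one | CN(C)/C=C/C(=O)c1cc(Br)cc(O)c1O
F9 | step 3 | 6-bromo-8-hydroxy-4H-chromen-4-one | O=c1ccoc2c(O)cc(Br)cc12
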